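The uptake ratio, 92.7 in south-west, is the pace at which substrate takes up dissolved reagent over the pace at which gas replaces it: the first-step constant times c(substrate), over the transfer coefficient.

    substrate + reagent → single product + by-product (k1 = 0.068 /M/min)
    reagent + single product → double product + by-product (k2 = 0.023 /M/min)
    reagent + double product → tris adduct + by-product (k3 = 0.010 /M/min)
    single product + capture agent → trapped intermediate (k4 = 0.17 /M/min)
    gas ⇌ reagent, rate k5*(csat - [reagent]) (k5 = 0.0022 /min, csat = 16 mM)
    substrate + single product → side product (k6 = 0.049 /M/min)

| flask | substrate | capture agent | gas | time |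
|---|---|---|---|---|
| east | 0.040 M | 0.0350 M | 16 mM (held) | 6.0 h |
| north-west | 0.10 M | 0.0350 M | 16 mM (held) | 6.0 h |
| west | 0.30 M | 0.0350 M | 16 mM (held) | 6.0 h |
| south-east | 1.0 M | 0.0350 M | 16 mM (held) | 6.0 h |
| south-west | 3.0 M | 0.0350 M | 16 mM (held) | 6.0 h |

- percentages count the substrate that a species holds: one side product counts as two
- at the start none of reagent is dissolved
- "hardly changes" means that all values lie within two and a half points (for a concentration: within two and a half percent of the largest)
- run time (east): 6.0 h

- [double product] at the end for east, north-west, west, south-east, south-west, in this order
- how that number moves from the first to the last of them (hardly changes / falls, then rises / rises all the way / rises, then falls / falls all the way)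

Where does c(reagent) level off? At a ratio of one, reached at c(substrate) = 0.0324 M, the two paces match and c(reagent) levels at half of saturation. With the later steps neglected and substrate near its charge, the level is saturation over one plus the ratio. South-west therefore levels at 1.71 × 10⁻⁴ M, and it gets there early, since its climb time, one over the sum of the two paces, is 4.85 min, far shorter than the run of 6.0 h.

Where does single product go? In south-west, side-product formation takes it 24.7 times as fast as capture, so it holds a quasi-steady level of 2.28 × 10⁻⁴ M.

What does that make of double product? It grows as the second-step constant times c(reagent) times c(single product), and single product is itself made from reagent, so c(reagent) enters squared. My reckoning gives 3.22 × 10⁻⁷ M in south-west and, with ratio 30.9, 2.58 × 10⁻⁶ M in south-east, so south-east ends higher than south-west. East is different: its climb time of 203 min is shorter than the run by a factor of just 1.77, so I do not rely on the level there and the reckoning stops. At equal c(reagent), north-west makes single product faster than east, so I expect a rise first, then the fall.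

The forecast reads 2.900 × 10⁻⁵ M, 3.300 × 10⁻⁵ M, 1.600 × 10⁻⁵ M, 2.300 × 10⁻⁶ M and 3.200 × 10⁻⁷ M, a row that rises, then falls, and holds that double product “collapses steeply as both reagent and single product are suppressed at high substrate”.

The simulation gives 2.96 × 10⁻⁵ M, 3.26 × 10⁻⁵ M, 1.46 × 10⁻⁵ M, 2.36 × 10⁻⁶ M and 3.13 × 10⁻⁷ M, a row that rises, then falls. South-west ends with c(reagent) at 1.72 × 10⁻⁴ M against the 1.71 × 10⁻⁴ M from its ratio, and west, with ratio 9.27, ends at 0.00162 M against 0.00156 M. East, with ratio 1.24, stands at 0.00605 M against 0.00715 M, with reagent at the end still made faster than it is used up, by a factor of 1.46.

The numbers of this flask were chosen freely; the result is computed.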